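**Retrosynthetic overview**

1. Rings A, C and B are bought complete as kaempferol. No ring is formed in the route; only the oxygen substituents are edited.
2. Feature used: on ring A, C8 lies para to the C5 hydroxyl (itself chelated to the C4 carbonyl) and C6 lies ortho to it, so a para-seeking oxidation of the 5-phenolate puts the missing oxygen on C8 and not on C6.
3. Target ⇐ 4'-O-prenyl bond (Mitsunobu on a 7-O-silylated triol) ⇐ triol 8 ⇐ hydrogenolysis and 8-O-methylation of hydroquinone 6.
4. 6 ⇐ C8–O bond by Elbs persulfate oxidation of 7,4'-bis(benzyloxy)-5-hydroxy-3-methoxyflavone 4.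
5. 4 ⇐ kaempferol by 7,4'-di-O-benzylation and 3-O-methylation.

Key step: step 3

Remark on the chemistry: sulfate 5 is drawn as its monopotassium salt, although in the alkaline medium its 5-OH is ionised as well.

**Route**

Step 1
Reactants: 1 kaempferol; 2 benzyl bromide
Product: 3 7,4'-bis(benzyloxy)-3,5-dihydroxyflavone
Conditions: BnBr (2.1 equiv), K2CO3 (2.2 equiv), DMF, 0 °C to rt
Reagents that add atoms: benzyl bromide, BrCc1ccccc1
Why: Williamson etherification under acidity control, in which the 7-OH and 4'-OH, the two most acidic phenols of kaempferol, should take up a limited charge of benzyl bromide ahead of the 3-OH and the chelated 5-OH.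

Step 2
Reactants: 3 7,4'-bis(benzyloxy)-3,5-dihydroxyflavone
Product: 4 7,4'-bis(benzyloxy)-5-hydroxy-3-methoxyflavone
Conditions: MeI (1.3 equiv), K2CO3 (1.5 equiv), acetone, reflux
Reagents that add atoms: iodomethane, CI
Why: Williamson O-methylation of the flavonol 3-OH, which is more acidic and more accessible than the 5-OH held in a six-membered hydrogen bond to the C4 carbonyl, as in the usual partial methylation of flavonols.

Step 3
Reactants: 4 7,4'-bis(benzyloxy)-5-hydroxy-3-methoxyflavone
Product: 6 7,4'-bis(benzyloxy)-5,8-dihydroxy-3-methoxyflavone, via potassium flavon-8-yl sulfate 5 (not isolated)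
Conditions: K2S2O8 (1.2 equiv), aq KOH, pyridine, 15 °C, N2, 24 h; acidify and remove unreacted 4; then dil. HCl, 90 °C, N2
Reagents that add atoms: potassium peroxodisulfate, [K+].[K+].[O-]S(=O)(=O)OOS(=O)(=O)[O-]
Why: In this Elbs persulfate oxidation the 5-phenolate of 4 attacks a peroxide oxygen of the peroxodisulfate dianion through its para carbon C8 with sulfate as leaving group, the cyclohexadienone formed tautomerises to the C8 aryl sulfate 5, and hot dilute acid then cleaves the S–O bond to leave the 8-OH. The closest known reaction type is the Elbs oxidation of 5-hydroxyflavones and 5-hydroxyflavonol ethers to their 5,8-dihydroxy derivatives. No ring is closed and no stereocenter is formed; the single new bond is C8–O, and its oxygen comes from the reagent. The step needs C8 over C6, which the intrinsic para preference of phenolate persulfate oxidation should secure because C8 is para and C6 ortho to O5, while the 5-OH is the only free phenol, so ring B and the benzyl ethers are not attacked. The benzyl ethers and the 3-OMe enol ether should survive the brief hydrolysis in dilute HCl, exclusion of air should keep the hydroquinone from passing to the 5,8-quinone, and unreacted 4 should be recoverable for recycling.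

Step 4
Reactants: 6 7,4'-bis(benzyloxy)-5,8-dihydroxy-3-methoxyflavone
Product: 7 7,4'-bis(benzyloxy)-5-hydroxy-3,8-dimethoxyflavone
Conditions: Me2SO4 (1.05 equiv), K2CO3 (1.2 equiv), acetone, reflux, N2
Reagents that add atoms: dimethyl sulfate, COS(=O)(=O)OC
Why: Williamson methylation with one equivalent of dimethyl sulfate should go to the unchelated 8-OH, because the 5-OH is tied up in the hydrogen bond to the C4 carbonyl and is far less nucleophilic, as in the standard partial methylation of 5,8-dihydroxyflavones.

Step 5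
Reactants: 7 7,4'-bis(benzyloxy)-5-hydroxy-3,8-dimethoxyflavone
Product: 8 5,7,4'-trihydroxy-3,8-dimethoxyflavone
Conditions: H2 (1 atm), 10% Pd/C, EtOAc–MeOH, rt
Reagents that add atoms: none
Why: Catalytic hydrogenolysis of the two benzyl aryl ethers over Pd/C at room temperature, under which the conjugated C2=C3 bond of the flavone and the methyl ethers are not expected to be touched.

Step 6
Reactants: 8 5,7,4'-trihydroxy-3,8-dimethoxyflavone
Product: 9 5,4'-dihydroxy-3,8-dimethoxy-7-(triisopropylsilyloxy)flavone
Conditions: TIPSCl (1.05 equiv), imidazole (2.2 equiv), DMF, 0 °C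
Reagents that add atoms: chlorotriisopropylsilane, CC(C)[Si](Cl)(C(C)C)C(C)C
Why: O-Silylation under acidity control, in which imidazole ionises appreciably only the 7-OH (a vinylogous acid para to the C4 carbonyl), so that one equivalent of the silyl chloride should be taken up there ahead of the less acidic 4'-OH and the chelated 5-OH.

Step 7
Reactants: 9 5,4'-dihydroxy-3,8-dimethoxy-7-(triisopropylsilyloxy)flavone; 10 3-methylbut-2-en-1-ol (prenol)
Product: 11 5-hydroxy-3,8-dimethoxy-4'-(3-methylbut-2-enyloxy)-7-(triisopropylsilyloxy)flavone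
Conditions: PPh3 (1.3 equiv), DIAD (1.3 equiv), THF, 0 °C to rt
Reagents that add atoms: 3-methylbut-2-en-1-ol, CC(C)=CCO
Why: Mitsunobu etherification of the only reactive phenol, the 4'-OH, by SN2 attack at the primary allylic carbon under neutral conditions, which should leave the aryl silyl ether and the chelated 5-OH untouched and give the unrearranged prenyl ether.

Step 8
Reactants: 11 5-hydroxy-3,8-dimethoxy-4'-(3-methylbut-2-enyloxy)-7-(triisopropylsilyloxy)flavone
Product: 12 5,7-dihydroxy-3,8-dimethoxy-4'-prenyloxyflavone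
Conditions: TBAF (1.1 equiv), AcOH (1.2 equiv), THF, 0 °C
Reagents that add atoms: none
Why: Fluoride-induced cleavage of the aryl silyl ether, buffered with acetic acid, to which the prenyl ether, the methyl ethers and the flavone core are inert.

**Compound list**

1 | kaempferol (3,5,7,4'-tetrahydroxyflavone) | O=c1c(O)c(-c2ccc(O)cc2)oc2cc(O)cc(O)c12 | starting material
2 | benzyl bromide | BrCc1ccccc1 | starting material
3 | 7,4'-bis(benzyloxy)-3,5-dihydroxyflavone | O=c1c(O)c(-c2ccc(OCc3ccccc3)cc2)oc2cc(OCc3ccccc3)cc(O)c12 | intermediate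
4 | 7,4'-bis(benzyloxy)-5-hydroxy-3-methoxyflavone | COc1c(-c2ccc(OCc3ccccc3)cc2)oc2cc(OCc3ccccc3)cc(O)c2c1=O | intermediate
5 | potassium 7,4'-bis(benzyloxy)-5-hydroxy-3-methoxyflavon-8-yl sulfate | COc1c(-c2ccc(OCc3ccccc3)cc2)oc2c(OS(=O)(=O)[O-])c(OCc3ccccc3)cc(O)c2c1=O.[K+] | intermediate
6 | 7,4'-bis(benzyloxy)-5,8-dihydroxy-3-methoxyflavone | COc1c(-c2ccc(OCc3ccccc3)cc2)oc2c(O)c(OCc3ccccc3)cc(O)c2c1=O | intermediate
7 | 7,4'-bis(benzyloxy)-5-hydroxy-3,8-dimethoxyflavone | COc1c(-c2ccc(OCc3ccccc3)cc2)oc2c(OC)c(OCc3ccccc3)cc(O)c2c1=O | intermediate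
8 | 5,7,4'-trihydroxy-3,8-dimethoxyflavone | COc1c(-c2ccc(O)cc2)oc2c(OC)c(O)cc(O)c2c1=O | intermediate
9 | 5,4'-dihydroxy-3,8-dimethoxy-7-(triisopropylsilyloxy)flavone | COc1c(-c2ccc(O)cc2)oc2c(OC)c(O[Si](C(C)C)(C(C)C)C(C)C)cc(O)c2c1=O | intermediate
10 | 3-methylbut-2-en-1-ol (prenol) | CC(C)=CCO | starting material
11 | 5-hydroxy-3,8-dimethoxy-4'-(3-methylbut-2-enyloxy)-7-(triisopropylsilyloxy)flavone | COc1c(-c2ccc(OCC=C(C)C)cc2)oc2c(OC)c(O[Si](C(C)C)(C(C)C)C(C)C)cc(O)c2c1=O | intermediate
12 | 5,7-dihydroxy-3,8-dimethoxy-4'-prenyloxyflavone | COc1c(-c2ccc(OCC=C(C)C)cc2)oc2c(OC)c(O)cc(O)c2c1=O | target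

**Step count**

Total: 8 steps. Longest linear sequence: 8 steps, from kaempferol 1.

**Steps most likely to fail**

Step 3. The oxidation may stall because the lipophilic phenolate dissolves poorly in the aqueous medium, and the hydroquinone formed may be over-oxidised to the quinone during hydrolysis and isolation. The fallback brings the C8 oxygen in by halogenation and copper-mediated methoxylation. It sets out from 4: benzylation of the chelated 5-OH (benzyl bromide 2, K2CO3, DMF, 80 °C) would give 5,7,4'-tris(benzyloxy)-3-methoxyflavone F1. With no free 5-OH left, electrophilic iodination (NIS, CF3CO2H cat., MeCN, rt) is expected at C8, the ring A position flanked by only one benzyloxy group, to give 5,7,4'-tris(benzyloxy)-8-iodo-3-methoxyflavone F2. Ullmann-type methoxylation (NaOMe, CuBr, MeOH–DMF, 110 °C) would then give 5,7,4'-tris(benzyloxy)-3,8-dimethoxyflavone F3. Hydrogenolysis of all three benzyl ethers (H2, 10% Pd/C, EtOAc–MeOH) comes back to the route at triol 8.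

Step 6. The silyl group may be taken up with poor site selectivity between O7 (flanked by the 8-OMe) and the unhindered O4', and the aryl silyl ether may be lost on purification. The fallback differentiates the two phenols by alkylation of the mono-phenolate with an acetal chloride and then uses base-mediated prenylation. It sets out from 8: 2-(trimethylsilyl)ethoxymethyl chloride (C[Si](C)(C)CCOCCl, 1.05 equiv) with iPr2NEt in CH2Cl2–DMF at 0 °C should alkylate the most acidic 7-OH to give 5,4'-dihydroxy-3,8-dimethoxy-7-{[2-(trimethylsilyl)ethoxy]methoxy}flavone F4. Prenyl bromide (CC(C)=CCBr) with K2CO3 in acetone at rt would etherify the 4'-OH to give 5-hydroxy-3,8-dimethoxy-4'-prenyloxy-7-{[2-(trimethylsilyl)ethoxy]methoxy}flavone F5. TBAF in THF–DMPU at 60 °C would remove the acetal and come back to the route at target 12.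

Step 1. Benzylation may run on to O3, or fail to separate the 4'-OH from the 3-OH, so that mixtures of di- and tri-benzyl ethers form. The fallback replaces direct alkylation by displacement of the most labile aryl acetates. It sets out from 1: Ac2O in pyridine would give kaempferol 3,5,7,4'-tetraacetate F6. Benzyl bromide 2 with K2CO3 and KI in refluxing acetone should exchange the 7- and 4'-acetoxy groups in turn for benzyloxy while the 3- and 5-acetates stay, giving 3,5-di-O-acetyl-7,4'-di-O-benzylkaempferol F7. Methanolysis (K2CO3, MeOH–THF, rt) comes back to the route at 3.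

**Further compounds**

F1 | step 3 | 5,7,4'-tris(benzyloxy)-3-methoxyflavone | COc1c(-c2ccc(OCc3ccccc3)cc2)oc2cc(OCc3ccccc3)cc(OCc3ccccc3)c2c1=O
F2 | step 3 | 5,7,4'-tris(benzyloxy)-8-iodo-3-methoxyflavone | COc1c(-c2ccc(OCc3ccccc3)cc2)oc2c(I)c(OCc3ccccc3)cc(OCc3ccccc3)c2c1=O
F3 | step 3 | 5,7,4'-tris(benzyloxy)-3,8-dimethoxyflavone | COc1c(-c2ccc(OCc3ccccc3)cc2)oc2c(OC)c(OCc3ccccc3)cc(OCc3ccccc3)c2c1=O
F4 | step 6 | 5,4'-dihydroxy-3,8-dimethoxy-7-{[2-(trimethylsilyl)ethoxy]methoxy}flavone | COc1c(-c2ccc(O)cc2)oc2c(OC)c(OCOCC[Si](C)(C)C)cc(O)c2c1=O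
F5 | step 6 | 5-hydroxy-3,8-dimethoxy-4'-prenyloxy-7-{[2-(trimethylsilyl)ethoxy]methoxy}flavone | COc1c(-c2ccc(OCC=C(C)C)cc2)oc2c(OC)c(OCOCC[Si](C)(C)C)cc(O)c2c1=O
F6 | step 1 | kaempferol 3,5,7,4'-tetraacetate | CC(=O)Oc1ccc(-c2oc3cc(OC(C)=O)cc(OC(C)=O)c3c(=O)c2OC(C)=O)cc1
F7 | step 1 | 3,5-di-O-acetyl-7,4'-di-O-benzylkaempferol | CC(=O)Oc1c(-c2ccc(OCc3ccccc3)cc2)oc2cc(OCc3ccccc3)cc(OC(C)=O)c2c1=O
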